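Readings and results were generated by integration with constants of no real substance, and the scatter is random.

Read mol% as mM first: a percent of the charge hides how much precatalyst the flask holds.

| flask | starting material | precatalyst | remark | time |
|---|---|---|---|---|
| west | 0.20 mM | 4.8 mol% | run made earlier |  |
| east | 0.20 mM | 11 mol% | run made earlier |  |
| south | 0.30 mM | 7.1 mol% | run made earlier |  |
| flask | 0.20 mM | 7.1 mol% |  | 20 min |

| run | time / min | target / % |
|---|---|---|
| west | 0.333 | 4.9 |
| west | 0.667 | 16.8 |
| west | 1.33 | 30.0 |
| west | 2.50 | 23.1 |
| west | 6.00 | 2.6 |
| west | 12.0 | 0 |
| west | 25.0 | 0.3 |
| east | 0.333 | 9.8 |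
| east | 0.667 | 27.6 |
| east | 1.33 | 24.2 |
| east | 2.50 | 5.9 |
| east | 6.00 | 0.5 |
| east | 12.0 | 0 |
| east | 25.0 | 0 |
| south | 0.333 | 10.5 |
| south | 0.833 | 30.6 |
| south | 2.50 | 5.2 |
| south | 8.00 | 0 |
| south | 25.0 | 0 |

(standard deviation of a reading: 0.5 percentage points)

- the numbers in the tables scatter by 0.5 percentage points (one standard deviation)

- time up to 20 min at which target stands highest
- the amount of target, in percent of the starting material charged, at that time
- earliest time at which at least nineteen twentieths of that best amount are there, in min
- latest time at which they still are, in min

Your hunch that this flask lands between west and east holds for [precatalyst], and one product gets there cheaply. South and east hold nearly the same [precatalyst], 0.0213 mM and 0.0220 mM, despite different starting material. Their first readings of target are close, 10.5% and 9.8%. So I treat [precatalyst] × time as the clock of these curves, and call its value at the highest target reading the peak exposure. It is read in west, at low [precatalyst], and in south, at high [precatalyst], and joined by the mean: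

west: 0.00960 mM × 1.33 min = 0.0128 mM·min

south: 0.0213 mM × 0.833 min = 0.0177 mM·min

mean: 0.0153 mM·min

flask: 0.0153 mM·min / 0.0142 mM = 1.07 min

This is my own figure, and it is coarse: the exposure read in south is 1.38 times that read in west. The highest readings of west and south, 30.0% and 30.6%, put the height for this flask near 30.0%.

The forecast starts from the same observation, “Percent curves follow absolute catalyst concentration”. It puts the peak later than my figure, at 1.13 min (1.02 min to 1.25 min), with 30.8% of target and a window from 0.91 min to 1.41 min.

The flask gives 30.6% at 1.18 min, with the window open from 0.949 min to 1.45 min.

    starting material → intermediate (k = 0.140 /s)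
    catalyst + intermediate → catalyst + target (k = 1390 /M/s)
    catalyst + target → catalyst + over-reaction product (k = 1960 /M/s)
    precatalyst → catalyst (k = 0.0341 /s)

The flask's best time is 1.10 peak exposures. At 0.0826 min, target has a half-life of 2.7 min by its step to over-reaction product, shorter than the 3.8 min of intermediate by the step that makes target.

Left until 12 min, the same flask reaches an exposure of 0.170 mM·min, which is 11.1 peak exposures and beyond the 0.115 mM·min at which west read 0% of target, so the reckoning expects a reading like that of west. Computed, that flask holds 0% target and >99.9% over-reaction product, after a highest target of 30.6%.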